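**Plan**
1. Ring numbering: O1, C2 (CH3), C3 (CH2OH), C4 (CH2CO2R), C5 (CO2Me), C6 (=CH–O1). Retrosynthetic cuts, in order: the three O–benzyl bonds; the C4–CH2 bond; a sacrificial ester link C6–O–C(=O); C6 lactol back to lactone; the C4=C5 bond and the O1–C6 acyl bond; the C3–C4 bond.
2. Enabling feature: C4 is the allylic terminus of the ring enol ether O1–C6=C5(CO2Me)–C4. The array C4–C5=C6–O is therefore the retron of a [3,3] shift from the transposed 3,6-dihydro-2H-pyran (C4=C5, acyloxy on the acetal carbon C6).
3. The hydroxytyrosyl half is brought in as its malonic half-acid and hung on C6 as an anomeric ester. A decarboxylative Ireland–Claisen rearrangement then delivers it to C4, and the tether atoms O–C(=O) leave as CO2.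
4. Forward order: crotyl alcohol → epoxide → vinyl opening (C3–C4) → malonate ester (O1–C6) → ozonolysis and Knoevenagel closure of the only ring (C4=C5) → lactol → coupling → rearrangement → hydrogenolysis.
5. Stereochemistry: C2 and C3 come from the Katsuki–Sharpless epoxidation and the invertive epoxide opening. The temporary C6 centre comes from the anomeric preference. C4 comes from suprafacial 1,3-chirality transfer C6 → C4, which is matched with attack anti to the C2 and C3 substituents.

Key step: step 11

Remark: commercial crotyl alcohol is taken as the E isomer. The C4 descriptor reads R at the malonate stage (15, 16, F3) and S at the acetate stage (17, 18) with no change in geometry. C6 of 8, F1 and F7, the malonate carbon of 15, 16 and F3, and the ketene acetal geometry of 14 are left open in the SMILES.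

Step 1
Reactants: 1 (E)-but-2-en-1-ol
Product: 2 [(2S,3S)-3-methyloxiran-2-yl]methanol
Conditions: Ti(OiPr)4 (5 mol%), L-(+)-DIPT (6 mol%), tBuOOH, 4 Å MS, CH2Cl2, −20 °C
Reagents that add atoms: tert-butyl hydroperoxide, CC(C)(C)OO
Why: Katsuki–Sharpless asymmetric epoxidation, in which the L-(+)-tartrate complex delivers oxygen to the face of the E-allylic alcohol that gives the (2S,3S)-trans-epoxide, fixing the future C2 as S and placing the centre that is to be inverted at the future C3.

Step 2
Reactants: 2 [(2S,3S)-3-methyloxiran-2-yl]methanol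
Product: 3 (2R,3S)-2-ethenylbutane-1,3-diol
Conditions: CH2=CHMgBr (3 equiv), CuI (10 mol%), THF–Et2O, −40 to −20 °C; H2O work-up
Reagents that add atoms: vinylmagnesium bromide, C=C[Mg]Br
Why: Copper-catalysed Grignard opening of a 2,3-epoxy alcohol, in which the magnesium alkoxide steers the vinyl group to the epoxide carbon next to CH2O (1,3-diol mode) with SN2 inversion, so the trans-epoxide gives the relative configuration that becomes 2,3-cis in the ring.

Step 3
Reactants: 3 (2R,3S)-2-ethenylbutane-1,3-diol
Product: 4 (2S,3R)-3-[(benzyloxy)methyl]pent-4-en-2-ol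
Conditions: NaH (1.0 equiv), BnBr (1.0 equiv), Bu4NI (cat.), THF, 0 °C to rt
Reagents that add atoms: benzyl bromide, BrCc1ccccc1
Why: Williamson etherification with one equivalent of base, in which the unhindered primary alkoxide should be alkylated faster than the secondary one flanked by the branch, and no stereocentre is touched.

Step 4
Reactants: 4 (2S,3R)-3-[(benzyloxy)methyl]pent-4-en-2-ol
Product: 5 (2S,3R)-3-[(benzyloxy)methyl]pent-4-en-2-yl methyl propanedioate
Conditions: ClC(O)CH2CO2Me, pyridine, CH2Cl2, 0 °C
Reagents that add atoms: methyl 3-chloro-3-oxopropanoate, COC(=O)CC(=O)Cl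
Why: O-acylation of the secondary alcohol by the malonic half-ester chloride (through the acylpyridinium ion or carbomethoxyketene) forms the O1–C6 bond and brings in C5, C6 and the methyl ester with retention at C2.

Step 5
Reactants: 5 (2S,3R)-3-[(benzyloxy)methyl]pent-4-en-2-yl methyl propanedioate
Product: 6 (2S,3R)-3-[(benzyloxy)methyl]-4-oxobutan-2-yl methyl propanedioate
Conditions: O3, CH2Cl2, −78 °C; Me2S, −78 °C to rt; water wash, used crude
Reagents that add atoms: ozone, [O-][O+]=O
Why: Ozonolysis with reductive work-up cleaves the only C=C bond, the benzyl ether and the malonate being inert at −78 °C if the gas stream is stopped at first excess, and the water wash removes formaldehyde, which would otherwise condense with the malonate in the next step, while the configurationally sensitive aldehyde is carried on crude.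

Step 6
Reactants: 6 (2S,3R)-3-[(benzyloxy)methyl]-4-oxobutan-2-yl methyl propanedioate
Product: 7 methyl (5R,6S)-5-[(benzyloxy)methyl]-6-methyl-2-oxo-5,6-dihydro-2H-pyran-3-carboxylate
Conditions: piperidine (10 mol%), AcOH (10 mol%), 4 Å MS, CH2Cl2, 0 °C to rt
Reagents that add atoms: none
Why: Intramolecular Knoevenagel condensation (6-exo-trig aldol addition of the malonate to the aldehyde, then dehydration), in which the malonate CH2 is by far the most acidic site, so ring closure should outrun enolisation of the aldehyde and leave C2 and C3 untouched.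

Step 7
Reactants: 7 methyl (5R,6S)-5-[(benzyloxy)methyl]-6-methyl-2-oxo-5,6-dihydro-2H-pyran-3-carboxylate
Product: 8 methyl (2S,3R)-3-[(benzyloxy)methyl]-6-hydroxy-2-methyl-3,6-dihydro-2H-pyran-5-carboxylate (equilibrating C6 epimers)
Conditions: iBu2AlH (1.05 equiv), CH2Cl2, −78 °C; aq. potassium sodium tartrate
Reagents that add atoms: none
Why: Half-reduction of a lactone to the lactol with iBu2AlH, in which the lactone carbonyl, locked in the more electrophilic E (s-trans) ester conformation, should take up hydride faster than the methyl ester, the tetrahedral aluminate chelated by that ester should persist at −78 °C, and 1,2-delivery is the normal mode of this reagent in CH2Cl2.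

Step 8
Reactants: 9 hydroxytyrosol [4-(2-hydroxyethyl)benzene-1,2-diol]
Product: 10 2-[3,4-bis(benzyloxy)phenyl]ethanol
Conditions: BnBr (2.2 equiv), K2CO3, acetone, reflux
Reagents that add atoms: benzyl bromide, BrCc1ccccc1
Why: Phenol-selective Williamson etherification, since K2CO3 deprotonates only the two catechol hydroxyl groups and leaves the aliphatic alcohol free.

Step 9
Reactants: 10 2-[3,4-bis(benzyloxy)phenyl]ethanol; 11 Meldrum's acid (2,2-dimethyl-1,3-dioxane-4,6-dione)
Product: 12 3-{2-[3,4-bis(benzyloxy)phenyl]ethoxy}-3-oxopropanoic acid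
Conditions: toluene, 100 °C
Reagents that add atoms: none
Why: Thermal alcoholysis of Meldrum's acid opens the dioxanedione with loss of acetone and gives the malonic acid monoester directly.

Step 10
Reactants: 8 methyl (2S,3R)-3-[(benzyloxy)methyl]-6-hydroxy-2-methyl-3,6-dihydro-2H-pyran-5-carboxylate; 12 3-{2-[3,4-bis(benzyloxy)phenyl]ethoxy}-3-oxopropanoic acid
Product: 13 (2S,3R,6S)-3-[(benzyloxy)methyl]-5-(methoxycarbonyl)-2-methyl-3,6-dihydro-2H-pyran-6-yl 2-[3,4-bis(benzyloxy)phenyl]ethyl propanedioate
Conditions: DCC, DMAP (5 mol%), CH2Cl2, −20 to 0 °C; chromatography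
Reagents that add atoms: none
Why: Steglich esterification of the mutarotating lactol (malonic half-acids acylate through the ketene under DCC), in which the temporary C6 centre should form mainly with the acyloxy group pseudoaxial and trans to C2–CH3, as favoured by the anomeric effect and by A(1,2) strain with the C5 ester, the minor 6-epimer being removed on silica.

Step 11
Reactants: 13 (2S,3R,6S)-3-[(benzyloxy)methyl]-5-(methoxycarbonyl)-2-methyl-3,6-dihydro-2H-pyran-6-yl 2-[3,4-bis(benzyloxy)phenyl]ethyl propanedioate
Product: 17 methyl (2S,3R,4S)-3-[(benzyloxy)methyl]-4-(2-{2-[3,4-bis(benzyloxy)phenyl]ethoxy}-2-oxoethyl)-2-methyl-3,4-dihydro-2H-pyran-5-carboxylate, via silyl ketene acetal 14 (not isolated), via rearranged trimethylsilyl ester 15 (not isolated), via malonic half-acid 16 (not isolated)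
Conditions: BSA (2 equiv), KOAc (10 mol%), toluene, rt to 60 °C; MeOH, evaporate; Et3N (20 mol%), toluene, 110 °C
Reagents that add atoms: none
Why: Proposed new method: BSA/KOAc silylates the malonate of 13 to the allyl silyl ketene acetal 14, whose nucleophilic carbon bonds to C4 while the C6–O bond breaks in one concerted suprafacial [3,3] shift that moves the ring alkene from C4=C5 to C5=C6, after which methanol frees acid 16 from silyl ester 15 and heating expels the former tether carbonyl as CO2 through the usual cyclic transition state of a malonic half-acid. The closest known reaction types are the Ireland–Claisen rearrangement of allyl malonates, the BSA/KOAc decarboxylative Claisen rearrangement of allylic sulfonylacetates and the Ireland–Claisen transfer from 3-O-acyl glycals to C1, and the untested part is running the shift in the opposite sense, from an anomeric acyloxy group on C6 of a 3,6-dihydro-2H-pyran to C4. It should be fast because the silyloxy donor on the ketene acetal, the ring oxygen O1 on the carbinol carbon C6 and the ester on the central allyl carbon C5 are all substituents known to accelerate Claisen rearrangements, and because the product gains the push–pull conjugation O1–C6=C5–CO2Me. No ring of the product is closed, the only cycle being the six-membered pericyclic transition state, whose chair or boat shape is irrelevant because the stereocentre at the malonate carbon is erased on decarboxylation. The one lasting new stereocentre, C4, is controlled by 1,3-chirality transfer from the temporary centre C6: the pseudoaxial C6–O bond lies on the ring face opposite to C2–CH3 and C3–CH2OBn, so the new C4–C bond forms on that same, also less hindered, face and gives the 3,4-trans arrangement (4S in 17). The selectivities needed are C4 over C6 (untethered ester enolate equivalents attack such allyl oxocarbenium systems at C6, as in carbon-Ferrier reactions) and concerted shift over ionisation, and the substrate secures both because the tether can reach only C4, the C5 ester destabilises the oxocarbenium ion, and any residual 6-epimer would have to react through a conformer with C2–CH3 axial under the migrating group.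

Step 12
Reactants: 17 methyl (2S,3R,4S)-3-[(benzyloxy)methyl]-4-(2-{2-[3,4-bis(benzyloxy)phenyl]ethoxy}-2-oxoethyl)-2-methyl-3,4-dihydro-2H-pyran-5-carboxylate
Product: 18 methyl (2S,3R,4S)-4-{2-[2-(3,4-dihydroxyphenyl)ethoxy]-2-oxoethyl}-3-(hydroxymethyl)-2-methyl-3,4-dihydro-2H-pyran-5-carboxylate (target)
Conditions: H2 (1 atm), 10% Pd/C, EtOAc, rt, air excluded on work-up
Reagents that add atoms: none
Why: Catalytic hydrogenolysis removes all three benzyl ethers at once under neutral aprotic conditions, which should spare the trisubstituted push–pull alkene C5=C6 and give the freed primary alcohol no catalyst for lactonisation onto the side-chain ester, and no stereocentre is touched.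

**Compound list**
1 | (E)-but-2-en-1-ol | C/C=C/CO | starting material
2 | [(2S,3S)-3-methyloxiran-2-yl]methanol | C[C@@H]1O[C@H]1CO | intermediate
3 | (2R,3S)-2-ethenylbutane-1,3-diol | C[C@H](O)[C@@H](CO)C=C | intermediate
4 | (2S,3R)-3-[(benzyloxy)methyl]pent-4-en-2-ol | C[C@H](O)[C@@H](COCc1ccccc1)C=C | intermediate
5 | (2S,3R)-3-[(benzyloxy)methyl]pent-4-en-2-yl methyl propanedioate | C[C@H](OC(=O)CC(=O)OC)[C@@H](COCc1ccccc1)C=C | intermediate
6 | (2S,3R)-3-[(benzyloxy)methyl]-4-oxobutan-2-yl methyl propanedioate | C[C@H](OC(=O)CC(=O)OC)[C@@H](COCc1ccccc1)C=O | intermediate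
7 | methyl (5R,6S)-5-[(benzyloxy)methyl]-6-methyl-2-oxo-5,6-dihydro-2H-pyran-3-carboxylate | C[C@@H]1OC(=O)C(C(=O)OC)=C[C@@H]1COCc1ccccc1 | intermediate
8 | methyl (2S,3R)-3-[(benzyloxy)methyl]-6-hydroxy-2-methyl-3,6-dihydro-2H-pyran-5-carboxylate (C6 epimers) | C[C@@H]1OC(O)C(C(=O)OC)=C[C@@H]1COCc1ccccc1 | intermediate
9 | hydroxytyrosol, 4-(2-hydroxyethyl)benzene-1,2-diol | OCCc1ccc(O)c(O)c1 | starting material
10 | 2-[3,4-bis(benzyloxy)phenyl]ethanol | OCCc1ccc(OCc2ccccc2)c(OCc2ccccc2)c1 | intermediate
11 | Meldrum's acid, 2,2-dimethyl-1,3-dioxane-4,6-dione | CC1(C)OC(=O)CC(=O)O1 | starting material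
12 | 3-{2-[3,4-bis(benzyloxy)phenyl]ethoxy}-3-oxopropanoic acid | OC(=O)CC(=O)OCCc1ccc(OCc2ccccc2)c(OCc2ccccc2)c1 | intermediate
13 | (2S,3R,6S)-3-[(benzyloxy)methyl]-5-(methoxycarbonyl)-2-methyl-3,6-dihydro-2H-pyran-6-yl 2-[3,4-bis(benzyloxy)phenyl]ethyl propanedioate | C[C@@H]1O[C@@H](OC(=O)CC(=O)OCCc2ccc(OCc3ccccc3)c(OCc3ccccc3)c2)C(C(=O)OC)=C[C@@H]1COCc1ccccc1 | intermediate
14 | trimethylsilyl ketene acetal of 13 (silylated on the anomeric ester carbonyl) | C[C@@H]1O[C@@H](OC(O[Si](C)(C)C)=CC(=O)OCCc2ccc(OCc3ccccc3)c(OCc3ccccc3)c2)C(C(=O)OC)=C[C@@H]1COCc1ccccc1 | intermediate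
15 | 2-[3,4-bis(benzyloxy)phenyl]ethyl trimethylsilyl 2-[(2S,3R,4R)-3-[(benzyloxy)methyl]-5-(methoxycarbonyl)-2-methyl-3,4-dihydro-2H-pyran-4-yl]propanedioate | COC(=O)C1=CO[C@@H](C)[C@@H](COCc2ccccc2)[C@@H]1C(C(=O)O[Si](C)(C)C)C(=O)OCCc1ccc(OCc2ccccc2)c(OCc2ccccc2)c1 | intermediate
16 | 3-{2-[3,4-bis(benzyloxy)phenyl]ethoxy}-2-[(2S,3R,4R)-3-[(benzyloxy)methyl]-5-(methoxycarbonyl)-2-methyl-3,4-dihydro-2H-pyran-4-yl]-3-oxopropanoic acid | COC(=O)C1=CO[C@@H](C)[C@@H](COCc2ccccc2)[C@@H]1C(C(=O)O)C(=O)OCCc1ccc(OCc2ccccc2)c(OCc2ccccc2)c1 | intermediate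
17 | methyl (2S,3R,4S)-3-[(benzyloxy)methyl]-4-(2-{2-[3,4-bis(benzyloxy)phenyl]ethoxy}-2-oxoethyl)-2-methyl-3,4-dihydro-2H-pyran-5-carboxylate | COC(=O)C1=CO[C@@H](C)[C@@H](COCc2ccccc2)[C@@H]1CC(=O)OCCc1ccc(OCc2ccccc2)c(OCc2ccccc2)c1 | intermediate
18 | methyl (2S,3R,4S)-4-{2-[2-(3,4-dihydroxyphenyl)ethoxy]-2-oxoethyl}-3-(hydroxymethyl)-2-methyl-3,4-dihydro-2H-pyran-5-carboxylate | COC(=O)C1=CO[C@@H](C)[C@@H](CO)[C@@H]1CC(=O)OCCc1ccc(O)c(O)c1 | target

Total steps: 12. Longest linear sequence: 10 (steps 1–7 and 10–12).

**Steps most likely to fail**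

Step 11. Loss of the lactolate from the enolised malonate (ketene extrusion) or ionisation of the anomeric ester may outrun the sigmatropic shift. Ion-pair collapse would also erode the facial fidelity. The fallback uses known chemistry, sets out from lactol 8 and half-acid 12, and comes back at half-acid 16.
- Lactol 8 is acetylated (Ac2O, pyridine) to the anomeric acetate F1.
- Acid 12 is alkylated with allyl bromide (K2CO3, DMF) to the allyl arylethyl malonate F2.
- The sodium enolate of F2 (NaH, THF, 0 °C) adds to C4 of F1 anti to the C2 and C3 substituents, and the resulting C5 ester enolate expels acetate from C6. This conjugate addition–elimination is the SN2′ mode known for malonates with Morita–Baylis–Hillman acetates, and it gives the triester F3.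
- Tsuji–Trost deallylation by zerovalent palladium (Pd(PPh3)4, morpholine, THF) then frees 16, which is decarboxylated as in the last stage of step 11.

Step 7. Hydride may be delivered to the methyl ester or in the conjugate sense, or a second reduction may follow ring opening of the aluminate. The fallback places the ester on C5 only after the lactone has been reduced. It sets out from alcohol 4 and comes back at lactol 8.
- Acryloyl chloride (Et3N, CH2Cl2) gives the acrylate F4.
- Ring-closing metathesis (second-generation Grubbs catalyst, CH2Cl2, reflux) gives the unsaturated lactone F5.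
- α-Iodination (I2, pyridine, CH2Cl2) gives the iodolactone F6.
- iBu2AlH at −78 °C, now without a competing ester, gives the iodolactol F7.
- Methoxycarbonylation of the vinyl iodide (PdCl2(PPh3)2, CO, MeOH, Et3N) gives 8.

Step 6. The malonate may be lost by β-elimination from the β-acyloxy aldehyde, and configuration at C3 may be lost by enolisation of the aldehyde or γ-deprotonation of the product. The fallback makes the C4=C5 bond intermolecularly on a substrate whose β-oxygen is a poor leaving group, and it closes the lactone last. It sets out from alcohol 4 and comes back at lactone 7.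
- TESCl and imidazole give the silyl ether F8.
- Ozonolysis (O3; Me2S) gives the aldehyde F9.
- Condensation with dimethyl malonate under TiCl4/pyridine (THF, 0 °C) gives the alkylidene malonate F10.
- AcOH–THF–H2O removes the silyl group, and the freed C2 hydroxyl lactonises onto the cis ester to give 7.

**Further compounds**
F1 | step 11 | methyl (2S,3R)-6-acetoxy-3-[(benzyloxy)methyl]-2-methyl-3,6-dihydro-2H-pyran-5-carboxylate (C6 epimers) | C[C@@H]1OC(OC(C)=O)C(C(=O)OC)=C[C@@H]1COCc1ccccc1
F2 | step 11 | allyl 2-[3,4-bis(benzyloxy)phenyl]ethyl propanedioate | C=CCOC(=O)CC(=O)OCCc1ccc(OCc2ccccc2)c(OCc2ccccc2)c1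
F3 | step 11 | allyl 2-[3,4-bis(benzyloxy)phenyl]ethyl 2-[(2S,3R,4R)-3-[(benzyloxy)methyl]-5-(methoxycarbonyl)-2-methyl-3,4-dihydro-2H-pyran-4-yl]propanedioate | COC(=O)C1=CO[C@@H](C)[C@@H](COCc2ccccc2)[C@@H]1C(C(=O)OCC=C)C(=O)OCCc1ccc(OCc2ccccc2)c(OCc2ccccc2)c1
F4 | step 7 | (2S,3R)-3-[(benzyloxy)methyl]pent-4-en-2-yl prop-2-enoate | C[C@H](OC(=O)C=C)[C@@H](COCc1ccccc1)C=C
F5 | step 7 | (5R,6S)-5-[(benzyloxy)methyl]-6-methyl-5,6-dihydro-2H-pyran-2-one | C[C@@H]1OC(=O)C=C[C@@H]1COCc1ccccc1
F6 | step 7 | (5R,6S)-5-[(benzyloxy)methyl]-3-iodo-6-methyl-5,6-dihydro-2H-pyran-2-one | C[C@@H]1OC(=O)C(I)=C[C@@H]1COCc1ccccc1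
F7 | step 7 | (5R,6S)-5-[(benzyloxy)methyl]-3-iodo-6-methyl-5,6-dihydro-2H-pyran-2-ol (C2 epimers) | C[C@@H]1OC(O)C(I)=C[C@@H]1COCc1ccccc1
F8 | step 6 | {[(2S,3R)-3-[(benzyloxy)methyl]pent-4-en-2-yl]oxy}triethylsilane | C[C@H](O[Si](CC)(CC)CC)[C@@H](COCc1ccccc1)C=C
F9 | step 6 | (2R,3S)-2-[(benzyloxy)methyl]-3-[(triethylsilyl)oxy]butanal | C[C@H](O[Si](CC)(CC)CC)[C@@H](COCc1ccccc1)C=O
F10 | step 6 | dimethyl 2-{(2R,3S)-2-[(benzyloxy)methyl]-3-[(triethylsilyl)oxy]butylidene}propanedioate | C[C@H](O[Si](CC)(CC)CC)[C@@H](COCc1ccccc1)C=C(C(=O)OC)C(=O)OC
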